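3 questions stand on this flask, and one concentration carries them.

substrate 0.80 M; gas phase 35 mM (held); protic impurity 0.0800 M; free catalyst 0.05 mol%; stray impurity 0.26 mM; time 80 min

    substrate + dissolved gas + free catalyst → free catalyst + target (k1 = 2600 M⁻² min⁻¹)
    dissolved gas + protic impurity → quenched reagent (k2 = 0.062 M⁻¹ min⁻¹)
    free catalyst + stray impurity → spent catalyst (k3 = 890 M⁻¹ min⁻¹)
    gas phase ⇌ dissolved gas, rate k4*(csat - [dissolved gas]) (k4 = 0.48 min⁻¹, csat = 35 mM)
    target ⇌ isomer of the product (K5 = 0.20, k5 = 0.0013 min⁻¹)

- at the start none of the gas is dissolved
- run time (flask): 80 min

1. target at 80 min, in percent of the substrate charged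
2. the change that raises the amount of target at 80 min, in percent of the substrate charged most ("none" if none brings more than 2 percentage points) (dusk / noon / winter / none)
3. amount of target at 80 min, in percent of the substrate charged, after dusk

- dusk: doubling the amount of free catalyst, all else as stated
- noon: doubling the transfer coefficient of step 4, all else as stated
- winter: doubling the saturation concentration of gas phase, all else as stated

Carry this number onto the bench: 0.140 mM of live catalyst, the charge of free catalyst minus the charge of stray impurity. Expect that loss to end early, because even against live catalyst the stray impurity has a half-life of 5.56 min, far shorter than the run. Then take [free catalyst] as the concentration that sets the rate. At half-spent substrate it takes up dissolved gas with a constant of 0.146 min⁻¹, slower than transfer at 0.48 min⁻¹, so expect [dissolved gas] near 26.9 mM. Treat the substrate as pseudo-first-order at that level, take off isomer of the product for half the run, and expect 51.4% of target.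

Leave the protic impurity alone: its quench halves dissolved gas in 140 min, much more slowly than the main step at 0.83 min. Compare the changes by their rates at half-spent substrate. Dusk leaves 0.540 mM live and [dissolved gas] near 16.1 mM, so choose dusk and expect 79.3%.

The forecast said 50%, dusk and 80%, reasoning that “catalyst limits the late stage”. The simulation gives 49.2%, dusk and 80.5%, with dusk gaining 31 percentage points, winter 26 points and noon 6.8 points.

Read 35.0% of the catalyst free in the flask at 80.0 min; live catalyst reckons 35.0%. With 6.5 × 10⁻⁵ M of stray impurity, a neighbour flask reckons 0.335 mM live and gives 69.9% of target. The flask is not at rest at 80 min, with 48.4% of substrate standing. Left to 800 min, ten times the run, the flask still reads 35.0% of free catalyst at 800 min. Substrate has fallen to 0.00707% at 800 min, and protic impurity to 19.8% at 800 min. Isomer of the product reads 16.6% at 800 min, beside 83.4% of target at 800 min.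

Its constants stand for no real mixture; what happens was integrated by code.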